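The plan disconnects C8–C9 and C12–C13 of the bicyclo[3.2.1]octane (rings C and D). The feature exploited is that the carbinol carbon C11 is the central atom of the three-carbon bridge C9–C11–C12, that the one-carbon bridge C14 is an unsubstituted methylene, and that bridgehead C8 is joined to C10 by the ester C7(=O)–O–C20. An oxyallyl cation spanning C9–C11–C12 is therefore added intramolecularly, (4+3), to a cyclopentadiene ester. One operation closes the δ-lactone and ring C, forms both bonds and sets C8, C9 and C13. The precursor is an enantiopure ring A chloromethyl ketone (C1 silyl ether, C6 menthyl acetal) whose C20 hydroxyl carries 3-methylcyclopentadiene-1-carboxylate.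

Key step: step 16

Remarks on the chemistry:
- Atom numbers are those of the ent-kaurane skeleton of the target; TBS = tert-butyldimethylsilyl.
- Assumption: the (5S) epimer of menthyl acetal 4 is the one that crystallises, as is usual for menthyloxybutenolides made from (+)-menthol; otherwise the epimers are separated by chromatography and the unwanted one is re-equilibrated with acid.
- The C6 acetal keeps the menthyl group of the auxiliary (exo, trans to C10) until step 19. No acetal exchange is then needed while the C20 hydroxyl is free, which would risk an internal C6/C20 acetal.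
- The diene acid is made from 3-methylcyclopent-2-en-1-one so that only 1,3-disubstituted cyclopentadienes can form. Compounds 21–24 equilibrate by 1,5-hydrogen shifts and are drawn as one tautomer.
- The chloromethyl ketone is carried as a vinyl chloride through the hydride steps, and C1 is set by a directed reduction.

Step 1
Reactants: 1 3-methylfuran-2-carboxylic acid
Product: 2 5-hydroxy-3-methylfuran-2(5H)-one (racemic)
Conditions: O2, rose bengal (cat.), visible light, MeOH, 0 °C
Reagents that add atoms: dioxygen, O=O
Why: Singlet-oxygen [4+2] addition across the furan and decarboxylative collapse of the endoperoxide (furan photooxygenation) leave the carbonyl next to the methyl-bearing carbon, which is the regiochemistry the C4 quaternary centre needs.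

Step 2
Reactants: 2 5-hydroxy-3-methylfuran-2(5H)-one; 3 (+)-menthol
Product: 4 (5S)-3-methyl-5-[(1S,2R,5S)-menthyloxy]furan-2(5H)-one
Conditions: camphorsulfonic acid (cat.), toluene, reflux with water separator; crystallisation from hexane, mother liquor re-equilibrated with acid
Reagents that add atoms: none
Why: Acid-catalysed pseudo-ester acetalisation with crystallisation of one epimer should give the single C6 acetal configuration from which all later absolute stereochemistry derives.

Step 3
Reactants: 4 menthyloxybutenolide; 5 (E)-1-methoxy-3-(trimethylsilyloxy)buta-1,3-diene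
Product: 7 ring A enone (C1 ketone; C2=C3; C4 methyl cis to H5) cis-fused to the C19 lactone/C6 menthyl acetal ring, via Diels–Alder adduct 6 (not isolated)
Conditions: 5 (3 equiv), toluene, 130 °C, sealed tube; then 0.5 M HCl, THF, 0 °C
Reagents that add atoms: none
Why: The thermal Diels–Alder reaction should occur on the butenolide face anti to the menthyloxy group, with the nucleophilic CH2 terminus of the diene bonding to the β-carbon (C5), so C4 and C5 are set cis in the absolute sense dictated by C6; acid then unmasks the ketone and eliminates methanol.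

Step 4
Reactants: 7 ring A enone
Product: 8 C10-hydroxymethylene enone (C20 as enolised formyl group)
Conditions: LiN(i-Pr)2 (1.1 equiv), THF, −78 °C; CF3CH2OCHO, −78 °C; dilute HCl work-up
Reagents that add atoms: 2,2,2-trifluoroethyl formate, O=COCC(F)(F)F
Why: The enone can enolise only toward C10 because C4 is quaternary, so kinetic deprotonation and Claisen-type C-formylation introduce C20 regiospecifically, with no stereocentre formed.

Step 5
Reactants: 8 hydroxymethylene enone; 9 2,3-dichloropropene
Product: 11 C10 quaternary aldehyde (formyl C20 cis to C6; 2-chloroallyl cis to H5), via O-(2-chloroallyl) enol ether 10 (not isolated)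
Conditions: 9 (1.5 equiv), K2CO3, NaI (cat.), acetone, reflux; filter, evaporate; mesitylene, 165 °C
Reagents that add atoms: none
Why: O-alkylation of the hydroxymethylene ketone followed by Claisen rearrangement should transfer the chloroallyl unit (C9, C11, C12) to C10 from the convex face of the cis-fused bicycle (the face of H5 and the C4 methyl, opposite the lactone ring), which sets C10.

Step 6
Reactants: 11 quaternary aldehyde
Product: 12 β-hydroxy ketone (C20 CH2OH; C1 ketone; C2–C3 saturated)
Conditions: LiBH(s-Bu)3 (2.3 equiv), THF, −78 °C; AcOH, −78 °C to rt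
Reagents that add atoms: none
Why: The hindered borohydride reduces the aldehyde by 1,2-addition and the β-unsubstituted enone by conjugate addition, and the C1 carbonyl stays masked as its lithium enolate until the quench, so it is kept for the directed reduction.

Step 7
Reactants: 12 β-hydroxy ketone
Product: 13 anti-1,3-diol (C1–OH axial, cis to the chloroallyl arm and trans to C20)
Conditions: Me4NBH(OAc)3 (5 equiv), MeCN/AcOH (1:1), −25 °C
Reagents that add atoms: none
Why: In this hydroxyl-directed (Evans–Saksena) reduction the borohydride binds to the C20 hydroxyl and delivers hydride to C1 from the C20 face, which sets C1 with its oxygen trans to C20 as in the target.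

Step 8
Reactants: 13 diol
Product: 14 1,20-bis(TBS) ether
Conditions: TBSOTf (3 equiv), 2,6-lutidine, CH2Cl2, 0 °C to rt
Reagents that add atoms: tert-butyldimethylsilyl triflate, CC(C)(C)[Si](C)(C)OS(=O)(=O)C(F)(F)F
Why: The silyl triflate silylates both the primary and the hindered axial secondary hydroxyl, and the pseudo-ester acetal is inert to the buffered conditions.

Step 9
Reactants: 14 bis(TBS) ether
Product: 16 C19 α-acetoxy ether (mixture of C19 epimers), via aluminium hemiacetal 15 (not isolated)
Conditions: i-Bu2AlH (1.3 equiv), CH2Cl2, −78 °C; then pyridine, DMAP, Ac2O, −78 to 0 °C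
Reagents that add atoms: acetic anhydride, CC(=O)OC(C)=O
Why: This is a reductive acetylation of the lactone: hydride addition gives an aluminium hemiacetal that is stable at low temperature and is trapped in situ as the acetate, while the silyl ethers, vinyl chloride and C6 acetal are untouched.

Step 10
Reactants: 16 α-acetoxy ether
Product: 17 cyclic ether acetal (C19H2–O–C6H–O-menthyl; C10 2-chloroallyl; 1,20-bis-TBS)
Conditions: Et3SiH (5 equiv), BF3·OEt2 (2 equiv), CH2Cl2, −78 °C
Reagents that add atoms: none
Why: In this ionic hydrogenation BF3 ionises the acetoxy ether to the C19 oxocarbenium ion, which the silane reduces; at −78 °C acetate should leave far faster than the menthyloxy group of the C6 dialkyl acetal, so C6 keeps its oxidation level and configuration.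

Step 11
Reactants: 17 vinyl chloride
Product: 18 chloromethyl ketone (ClC12H2–C11(=O)–C9H2 on C10; 1,20-bis-TBS)
Conditions: NaOCl (aq., 1.5 equiv), AcOH, acetone, 0 °C
Reagents that add atoms: sodium hypochlorite, [Na+].[O-]Cl; water, O
Why: Hypochlorous acid chlorinates the terminal carbon of the vinyl chloride and water captures the chlorine-stabilised cation, which loses HCl (vinyl halide to α-haloketone oxidation), so chlorine ends on C12 and the carbonyl on C11.

Step 12
Reactants: 18 bis(TBS) chloromethyl ketone
Product: 19 C20 alcohol (chloromethyl ketone; C1–OTBS), in equilibrium with its cyclic hemiketal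
Conditions: HF·pyridine, pyridine, THF, 0 °C
Reagents that add atoms: none
Why: Buffered fluoride cleaves the primary silyl ether much faster than the axial secondary one next to quaternary C10, and the near-neutral medium avoids both acetal exchange with the freed hydroxyl and alkoxide attack on the chloroketone.

Step 13
Reactants: 20 3-methylcyclopent-2-en-1-one
Product: 21 4-methylcyclopenta-1,3-dien-2-yl trifluoromethanesulfonate
Conditions: LiN(i-Pr)2, THF, −78 °C; PhNTf2, −78 to 0 °C; aq. NH4Cl work-up, used at once
Reagents that add atoms: N-phenylbis(trifluoromethanesulfonimide), O=S(=O)(N(c1ccccc1)S(=O)(=O)C(F)(F)F)C(F)(F)F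
Why: Kinetic α′-deprotonation and O-sulfonylation give the cross-conjugated dienyl triflate, which fixes the 1,3 relationship between the future carboxyl and the methyl group.

Step 14
Reactants: 21 dienyl triflate
Product: 22 3-methylcyclopenta-1,3-diene-1-carboxylic acid (equilibrating tautomers)
Conditions: Pd(OAc)2 (5 mol %), Fe(C5H4PPh2)2 (dppf, 10 mol %), CO (1 atm), Et3N, DMF/H2O, 25 °C; cold dilute HCl work-up, used at once
Reagents that add atoms: carbon monoxide, [C-]#[O+]; water, O
Why: Palladium-catalysed hydroxycarbonylation of the alkenyl triflate (oxidative addition, CO insertion, hydrolysis of the acylpalladium) installs C7, and 1,5-hydrogen shifts then equilibrate the ring tautomers.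

Step 15
Reactants: 19 C20 alcohol; 22 diene acid
Product: 23 key-step precursor (19 esterified at C20 with 3-methylcyclopenta-1,3-diene-1-carboxylic acid)
Conditions: 22 (3 equiv), N,N'-diisopropylcarbodiimide, DMAP (cat.), CH2Cl2, 0 °C; rapid filtration through silica, used at once
Reagents that add atoms: none
Why: Steglich esterification under near-neutral conditions (via the acylpyridinium or the ketene derived from it) should acylate the neopentyl C20 hydroxyl without touching the chloroketone or the acetal.

Step 16
Reactants: 23 key-step precursor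
Product: 25 pentacyclic C11 ketone (C15=C16 alkene with 16-methyl; δ-lactone; C1–OTBS; C6 O-menthyl), via oxyallyl cation 24 (not isolated)
Conditions: Et3N (2 equiv), CF3CH2OH, 0.002 M (slow addition of 23), 0 to 25 °C
Reagents that add atoms: none
Why: Proposed new method: Et3N enolises the ketone toward C9 and chloride leaves C12 in the ionising solvent, giving the Z-configured oxyallyl cation 24 (C9–C11–C12), which adds across the diene termini C8 and C13 of the 1-carboxy-3-methyl tautomer, the unhindered C12 bonding to C13 ahead of the hindered C9–C8 bond while the charge is relayed to the methyl-bearing C16. The closest known reaction type is the intramolecular (4+3) cycloaddition of α-haloketone-derived oxyallyl cations with tethered furans and alkyl-substituted cyclopentadienes under amine/fluoroalcohol conditions; a cyclopentadiene that carries the tethering ester is the untested element. The δ-lactone (C10–C20–O–C7–C8–C9) closes by 6-exo attack of C9 on C8 over the four-atom tether, and ring C (C8–C9–C11–C12–C13–C14) closes as part of the bicyclo[3.2.1]octene by the (4+3) union on the same diene face. C8 and C13 are fixed relative to each other by suprafacial addition to the ring diene and relative to C10 by the cation face that the axial C20 arm can reach when the bulkier C5 flank eclipses the small C9–H and the C1 flank (silyl ether axial, pointing away) lies beside C11–O; C9 is set by the extended arrangement of the Z cation, which puts C10 anti to the C15–C16 bridge. The step needs one tautomer, one diene face and the extended mode: the tautomers equilibrate by 1,5-hydrogen shifts (faster with the amine), the competing 1-carboxy-4-methyl tautomer would have to join C12 to a methyl-substituted carbon and should react more slowly, and a C9 epimer from a compact approach could be corrected by enolisation toward the C11 ketone. High dilution and immediate use of 23 suppress dimerisation of the diene ester.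

Step 17
Reactants: 25 pentacyclic C11 ketone
Product: 26 C11 alcohol (11-OH cis to C10; equatorial on ring C)
Conditions: NaBH4, MeOH/CH2Cl2, −20 °C
Reagents that add atoms: none
Why: In this ketone reduction the exo face of C11 is screened by the axial C9–C10 bond and the ring A substituents on C10, so the small hydride should attack from the side of the C15–C16 alkene and set C11 as in the target.

Step 18
Reactants: 26 C11 alcohol
Product: 27 1,11-bis(TBS) ether
Conditions: TBSOTf, 2,6-lutidine, CH2Cl2, 0 °C to rt
Reagents that add atoms: tert-butyldimethylsilyl triflate, CC(C)(C)[Si](C)(C)OS(=O)(=O)C(F)(F)F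
Why: Silyl triflate protection of the hindered secondary alcohol keeps C11 from being acetylated or oxidised in the following steps.

Step 19
Reactants: 27 bis(TBS) ether
Product: 28 C6 lactol (anomer mixture)
Conditions: AcOH/THF/H2O (3:1:1), 45 °C
Reagents that add atoms: water, O
Why: Mild aqueous acid hydrolyses the 2-alkoxytetrahydrofuran acetal through the C6 oxocarbenium ion, while the hindered secondary silyl ethers, the lactone and the trisubstituted alkene should survive.

Step 20
Reactants: 28 lactol
Product: 29 C6 acetate (OAc trans to C10 and cis to H5)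
Conditions: Ac2O, pyridine, DMAP (cat.), CH2Cl2, 0 °C
Reagents that add atoms: acetic anhydride, CC(=O)OC(C)=O
Why: The lactol anomers equilibrate and the exo hydroxyl on the convex face is acylated fastest, which should set C6 with the acetate trans to the C5–C10 bond as in the target.

Step 21
Reactants: 29 C6 acetate
Product: 31 1,11-bis(TBS) ether of the target (C15 ketone; exocyclic C16=C17), via C15 hydroperoxide 30 (not isolated)
Conditions: O2, tetraphenylporphyrin (cat.), visible light, CH2Cl2, 0 °C; then Ac2O, pyridine, DMAP (cat.), 0 to 25 °C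
Reagents that add atoms: dioxygen, O=O
Why: In the Schenck ene reaction singlet oxygen can abstract only a C17 methyl hydrogen (C13 is a bridgehead and C8 has no hydrogen), giving the C15 hydroperoxide with the exocyclic alkene, which acetic anhydride/pyridine dehydrates (Kornblum–DeLaMare type) to the enone.

Step 22
Reactants: 31 bis(TBS) enone
Product: 32 target
Conditions: HF·pyridine, pyridine, THF, 0 to 25 °C
Reagents that add atoms: none
Why: Buffered fluoride desilylation frees the C1 and C11 hydroxyls without base, so the anomeric acetate and the α-methylene ketone are preserved.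

Compound list
1 | 3-methylfuran-2-carboxylic acid | Cc1ccoc1C(=O)O | starting material
2 | 5-hydroxy-3-methylfuran-2(5H)-one (racemic) | CC1=CC(O)OC1=O | intermediate
3 | (+)-menthol, (1S,2R,5S) | O[C@H]1C[C@@H](C)CC[C@@H]1C(C)C | starting material
4 | (5S)-3-methyl-5-[(1S,2R,5S)-menthyloxy]furan-2(5H)-one | CC1=C[C@@H](O[C@H]2C[C@@H](C)CC[C@@H]2C(C)C)OC1=O | intermediate
5 | (E)-1-methoxy-3-(trimethylsilyloxy)buta-1,3-diene | CO/C=C/C(=C)O[Si](C)(C)C | starting material
6 | Diels–Alder adduct (C1 silyl enol ether, 3-methoxy, endo; lactone ring cis-fused at C4–C5) | C[Si](C)(C)OC1=C[C@@H](OC)[C@@]2(C)C(=O)O[C@H](O[C@H]3C[C@@H](C)CC[C@@H]3C(C)C)[C@H]2C1 | intermediate (not isolated)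
7 | ring A enone (C1 ketone, C2=C3, C4 methyl cis to H5) cis-fused to the C19 lactone/C6 menthyl acetal ring (O-menthyl trans to C10) | O=C1C=C[C@@]2(C)C(=O)O[C@H](O[C@H]3C[C@@H](C)CC[C@@H]3C(C)C)[C@H]2C1 | intermediate
8 | C10-hydroxymethylene enone | O/C=C1\C(=O)C=C[C@@]2(C)C(=O)O[C@H](O[C@H]3C[C@@H](C)CC[C@@H]3C(C)C)[C@H]21 | intermediate
9 | 2,3-dichloropropene | C=C(Cl)CCl | starting material
10 | O-(2-chloroallyl) enol ether of 8 | C=C(Cl)COC=C1C(=O)C=C[C@@]2(C)C(=O)O[C@H](O[C@H]3C[C@@H](C)CC[C@@H]3C(C)C)[C@H]21 | intermediate (not isolated)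
11 | C10 quaternary aldehyde (formyl cis to C6, 2-chloroallyl cis to H5) | C=C(Cl)C[C@]1(C=O)C(=O)C=C[C@@]2(C)C(=O)O[C@H](O[C@H]3C[C@@H](C)CC[C@@H]3C(C)C)[C@H]21 | intermediate
12 | β-hydroxy ketone (C20 CH2OH, C1 ketone) | C=C(Cl)C[C@]1(CO)C(=O)CC[C@@]2(C)C(=O)O[C@H](O[C@H]3C[C@@H](C)CC[C@@H]3C(C)C)[C@H]21 | intermediate
13 | anti-1,3-diol (C1–OH trans to C20) | C=C(Cl)C[C@]1(CO)[C@H](O)CC[C@@]2(C)C(=O)O[C@H](O[C@H]3C[C@@H](C)CC[C@@H]3C(C)C)[C@H]21 | intermediate
14 | 1,20-bis(TBS) ether of 13 | C=C(Cl)C[C@]1(CO[Si](C)(C)C(C)(C)C)[C@H](O[Si](C)(C)C(C)(C)C)CC[C@@]2(C)C(=O)O[C@H](O[C@H]3C[C@@H](C)CC[C@@H]3C(C)C)[C@H]21 | intermediate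
15 | C19 diisobutylaluminium hemiacetal | C=C(Cl)C[C@]1(CO[Si](C)(C)C(C)(C)C)[C@H](O[Si](C)(C)C(C)(C)C)CC[C@@]2(C)C(O[Al](CC(C)C)CC(C)C)O[C@H](O[C@H]3C[C@@H](C)CC[C@@H]3C(C)C)[C@H]21 | intermediate (not isolated)
16 | C19 α-acetoxy ether (C19 epimers) | C=C(Cl)C[C@]1(CO[Si](C)(C)C(C)(C)C)[C@H](O[Si](C)(C)C(C)(C)C)CC[C@@]2(C)C(OC(C)=O)O[C@H](O[C@H]3C[C@@H](C)CC[C@@H]3C(C)C)[C@H]21 | intermediate
17 | cyclic ether acetal (C19H2–O–C6H–O-menthyl) with C10 2-chloroallyl, 1,20-bis(TBS) | C=C(Cl)C[C@]1(CO[Si](C)(C)C(C)(C)C)[C@H](O[Si](C)(C)C(C)(C)C)CC[C@@]2(C)CO[C@H](O[C@H]3C[C@@H](C)CC[C@@H]3C(C)C)[C@H]21 | intermediate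
18 | chloromethyl ketone, 1,20-bis(TBS) | ClCC(=O)C[C@]1(CO[Si](C)(C)C(C)(C)C)[C@H](O[Si](C)(C)C(C)(C)C)CC[C@@]2(C)CO[C@H](O[C@H]3C[C@@H](C)CC[C@@H]3C(C)C)[C@H]21 | intermediate
19 | chloromethyl ketone with free C20 hydroxyl, C1–OTBS | ClCC(=O)C[C@]1(CO)[C@H](O[Si](C)(C)C(C)(C)C)CC[C@@]2(C)CO[C@H](O[C@H]3C[C@@H](C)CC[C@@H]3C(C)C)[C@H]21 | intermediate
20 | 3-methylcyclopent-2-en-1-one | CC1=CC(=O)CC1 | starting material
21 | 4-methylcyclopenta-1,3-dien-2-yl trifluoromethanesulfonate | CC1=CC(OS(=O)(=O)C(F)(F)F)=CC1 | intermediate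
22 | 3-methylcyclopenta-1,3-diene-1-carboxylic acid (tautomer mixture) | CC1=CCC(C(=O)O)=C1 | intermediate
23 | key-step precursor: chloromethyl ketone bearing the diene ester on C20 | ClCC(=O)C[C@]1(COC(=O)C3=CC(C)=CC3)[C@H](O[Si](C)(C)C(C)(C)C)CC[C@@]2(C)CO[C@H](O[C@H]4C[C@@H](C)CC[C@@H]4C(C)C)[C@H]21 | intermediate
24 | Z-oxyallyl cation (C9–C11–C12) | [O-]/C([CH2+])=C\[C@]1(COC(=O)C3=CC(C)=CC3)[C@H](O[Si](C)(C)C(C)(C)C)CC[C@@]2(C)CO[C@H](O[C@H]4C[C@@H](C)CC[C@@H]4C(C)C)[C@H]21 | intermediate (not isolated)
25 | (4+3) adduct: pentacyclic C11 ketone, C15=C16 alkene with 16-methyl | CC1=C[C@]23C[C@H]1CC(=O)[C@H]2[C@]1(COC3=O)[C@H](O[Si](C)(C)C(C)(C)C)CC[C@@]2(C)CO[C@H](O[C@H]4C[C@@H](C)CC[C@@H]4C(C)C)[C@H]21 | intermediate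
26 | C11 alcohol | CC1=C[C@]23C[C@H]1C[C@@H](O)[C@H]2[C@]1(COC3=O)[C@H](O[Si](C)(C)C(C)(C)C)CC[C@@]2(C)CO[C@H](O[C@H]4C[C@@H](C)CC[C@@H]4C(C)C)[C@H]21 | intermediate
27 | 1,11-bis(TBS) ether | CC1=C[C@]23C[C@H]1C[C@@H](O[Si](C)(C)C(C)(C)C)[C@H]2[C@]1(COC3=O)[C@H](O[Si](C)(C)C(C)(C)C)CC[C@@]2(C)CO[C@H](O[C@H]4C[C@@H](C)CC[C@@H]4C(C)C)[C@H]21 | intermediate
28 | C6 lactol (anomers) | CC1=C[C@]23C[C@H]1C[C@@H](O[Si](C)(C)C(C)(C)C)[C@H]2[C@]1(COC3=O)[C@H](O[Si](C)(C)C(C)(C)C)CC[C@@]2(C)COC(O)[C@H]21 | intermediate
29 | C6 acetate | CC1=C[C@]23C[C@H]1C[C@@H](O[Si](C)(C)C(C)(C)C)[C@H]2[C@]1(COC3=O)[C@H](O[Si](C)(C)C(C)(C)C)CC[C@@]2(C)CO[C@H](OC(C)=O)[C@H]21 | intermediate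
30 | C15 hydroperoxide with exocyclic C16=C17 | C=C1C(OO)[C@]23C[C@H]1C[C@@H](O[Si](C)(C)C(C)(C)C)[C@H]2[C@]1(COC3=O)[C@H](O[Si](C)(C)C(C)(C)C)CC[C@@]2(C)CO[C@H](OC(C)=O)[C@H]21 | intermediate (not isolated)
31 | 1,11-bis(TBS) ether of the target | C=C1C(=O)[C@]23C[C@H]1C[C@@H](O[Si](C)(C)C(C)(C)C)[C@H]2[C@]1(COC3=O)[C@H](O[Si](C)(C)C(C)(C)C)CC[C@@]2(C)CO[C@H](OC(C)=O)[C@H]21 | intermediate
32 | target | C=C1C(=O)[C@]23C[C@H]1C[C@@H](O)[C@H]2[C@]1(COC3=O)[C@H](O)CC[C@@]2(C)CO[C@H](OC(C)=O)[C@H]21 | target

Total step count: 22 (steps 13 and 14 make the diene acid on a side branch).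
Longest linear sequence: 20 steps (1–12 and 15–22).

Steps most likely to fail

1. Step 16 (proposed new method).
What may go wrong: capture of the oxyallyl cation by the ester-deactivated diene may be slower than solvent trapping or Favorskii-type collapse. Reaction may also leak through the 1-carboxy-4-methyl tautomer, the other diene face or the compact mode, and the diene ester may dimerise before ionisation.
Fallback, known chemistry, setting out from 19 and returning at 25: an intramolecular Diels–Alder reaction for the lactone and ring C, then a vinyl-radical closure of ring D.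
- Diethyl malonate is alkylated with 2,3-dibromopropene (NaH, THF) to diethyl 2-(2-bromoallyl)malonate F1. This is saponified (KOH) to 2-(2-bromoallyl)malonic acid F2 and methylenated with decarboxylation (paraformaldehyde, Et2NH, reflux) to 4-bromo-2-methylenepent-4-enoic acid F3.
- Alcohol 19 is esterified with F3 (carbodiimide, DMAP) to the acrylate ester F4.
- PPh3 (toluene, 60 °C) turns the chloromethyl ketone into the phosphonium chloride F5, and K2CO3 with aqueous formaldehyde (Wittig methylenation) gives the vinyl ketone F6.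
- TBSOTf/Et3N gives the (Z)-2-silyloxydiene F7.
- Heating (toluene, 170 °C) should bring about the intramolecular Diels–Alder reaction with the tethered acrylate, forming C8–C9 and C13–C14 and closing the δ-lactone and ring C to give the silyl enol ether F8.
- IBX with 4-methoxypyridine N-oxide oxidises F8 to the C12=C13 enone F9.
- Bu3SnH/AIBN closes ring D by 5-exo addition of the C16 vinyl radical to C13, giving the C11 ketone with exocyclic C16=C17, the methylene ketone F10.
- Acid-catalysed migration of that alkene into the ring (a trace of TsOH or I2, benzene) returns to 25.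

2. Step 10.
What may go wrong: the C6 menthyl acetal may ionise alongside the C19 acetate, which leads to over-reduction or loss of the C6 configuration.
Fallback, setting out from 14 and returning at 17: the deoxygenation is done by a radical instead of a cation. Reduction with i-Bu2AlH (−78 °C) and aqueous work-up gives the C19 lactol F11. PhOC(S)Cl/pyridine/DMAP gives the C19 O-phenyl thionocarbonate F12. Bu3SnH/AIBN (toluene, 90 °C, Barton–McCombie deoxygenation) then removes the C19 oxygen through the anomeric radical and gives 17, leaving the C6 acetal untouched.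

3. Step 17.
What may go wrong: hydride may attack from the exo face and give the C11 epimer.
Fallback, setting out from 25 and returning at 26: kinetic hydride delivery is replaced by electron-transfer reduction with protonation under thermodynamic control (SmI2, THF/i-PrOH, −78 to 0 °C), the method that gives equatorial alcohols from bicyclo[3.2.1]oct-6-en-3-ones. Any epimer already formed is first returned to 25 by oxidation. No new compound is made.

Further compounds
F1 | step 16 | diethyl 2-(2-bromoallyl)malonate | CCOC(=O)C(CC(Br)=C)C(=O)OCC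
F2 | step 16 | 2-(2-bromoallyl)malonic acid | OC(=O)C(CC(Br)=C)C(O)=O
F3 | step 16 | 4-bromo-2-methylenepent-4-enoic acid | C=C(Br)CC(=C)C(=O)O
F4 | step 16 | C20 2-(2-bromoallyl)acrylate of 19 | ClCC(=O)C[C@]1(COC(=O)C(=C)CC(Br)=C)[C@H](O[Si](C)(C)C(C)(C)C)CC[C@@]2(C)CO[C@H](O[C@H]3C[C@@H](C)CC[C@@H]3C(C)C)[C@H]21
F5 | step 16 | acylmethyl triphenylphosphonium chloride from F4 | [Cl-].c1ccccc1[P+](c1ccccc1)(c1ccccc1)CC(=O)C[C@]1(COC(=O)C(=C)CC(Br)=C)[C@H](O[Si](C)(C)C(C)(C)C)CC[C@@]2(C)CO[C@H](O[C@H]3C[C@@H](C)CC[C@@H]3C(C)C)[C@H]21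
F6 | step 16 | vinyl ketone | C=CC(=O)C[C@]1(COC(=O)C(=C)CC(Br)=C)[C@H](O[Si](C)(C)C(C)(C)C)CC[C@@]2(C)CO[C@H](O[C@H]3C[C@@H](C)CC[C@@H]3C(C)C)[C@H]21
F7 | step 16 | (Z)-2-silyloxydiene | C=C/C(O[Si](C)(C)C(C)(C)C)=C/[C@]1(COC(=O)C(=C)CC(Br)=C)[C@H](O[Si](C)(C)C(C)(C)C)CC[C@@]2(C)CO[C@H](O[C@H]3C[C@@H](C)CC[C@@H]3C(C)C)[C@H]21
F8 | step 16 | intramolecular Diels–Alder adduct (C11 silyl enol ether, lactone, C8 2-bromoallyl) | C=C(Br)C[C@]23CCC=C(O[Si](C)(C)C(C)(C)C)[C@H]2[C@]1(COC3=O)[C@H](O[Si](C)(C)C(C)(C)C)CC[C@@]2(C)CO[C@H](O[C@H]4C[C@@H](C)CC[C@@H]4C(C)C)[C@H]21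
F9 | step 16 | C11 ketone with C12=C13 enone | C=C(Br)C[C@]23CC=CC(=O)[C@H]2[C@]1(COC3=O)[C@H](O[Si](C)(C)C(C)(C)C)CC[C@@]2(C)CO[C@H](O[C@H]4C[C@@H](C)CC[C@@H]4C(C)C)[C@H]21
F10 | step 16 | C11 ketone with exocyclic C16=C17 | C=C1C[C@]23C[C@H]1CC(=O)[C@H]2[C@]1(COC3=O)[C@H](O[Si](C)(C)C(C)(C)C)CC[C@@]2(C)CO[C@H](O[C@H]4C[C@@H](C)CC[C@@H]4C(C)C)[C@H]21
F11 | step 10 | C19 lactol | C=C(Cl)C[C@]1(CO[Si](C)(C)C(C)(C)C)[C@H](O[Si](C)(C)C(C)(C)C)CC[C@@]2(C)C(O)O[C@H](O[C@H]3C[C@@H](C)CC[C@@H]3C(C)C)[C@H]21
F12 | step 10 | C19 O-phenyl thionocarbonate | C=C(Cl)C[C@]1(CO[Si](C)(C)C(C)(C)C)[C@H](O[Si](C)(C)C(C)(C)C)CC[C@@]2(C)C(OC(=S)Oc3ccccc3)O[C@H](O[C@H]3C[C@@H](C)CC[C@@H]3C(C)C)[C@H]21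
F0 | step 17 | none | none
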